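**Retrosynthetic overview**
1. Numbering: ring A (seven-membered) = C1 (angelate carbinol), C2=C3 (CH3 on C3), C4H2, C5 (veratrate carbinol), C6 (fusion CH), C7 (fusion C-CH3). Ring B (five-membered) = C6, C7, C8H2, C9H2, C10 (isopropyl carbinol). The target is (1R,5S,6S,7S,10R).
2. Feature used: the only ring alkene, C2=C3, lies in ring A opposite the C6-C7 fusion bond. All five stereocentres sit on ring B or on a carbon attached to it. Cutting C2=C3 (ring-closing metathesis) therefore leaves a fully stereodefined cyclopentane with a C1 vinyl carbinol arm on C7 and, trans to it, a C3 isopropenyl arm on C6.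
3. The angelate goes on last. C1 grows from a CH2OPMB group on C7 through aldehyde, vinyl ketone and CBS reduction. The veratrate is placed on C5 directly after C10 is made by isopropylcerium addition to the ring B ketone.
4. C5-C6 comes from an anti-selective boron aldol of the regiodefined C6=C10 enolate with 3-methylbut-3-enal. That enolate and the quaternary C7 come from a copper-catalysed asymmetric methyl conjugate addition to 3-(PMBOCH2)cyclopent-2-enone.
5. Ring order: ring B is present from the start (3-ethoxycyclopent-2-enone). Ring A is the only ring formed, at step 15.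

Key step: step 15

Assumption: the (S,S)-phosphoramidite is taken to send methyl to the enone face that makes C7 S; if the sense proves opposite, the (R,R)-ligand is used and nothing else changes.

**Step 1**
Reactants: 1 4-methoxybenzyl alcohol; 2 tributyl(iodomethyl)stannane
Product: 4 tributyl{[(4-methoxybenzyl)oxy]methyl}stannane, via sodium 4-methoxybenzyl alkoxide 3 (not isolated)
Conditions: NaH, THF-DMF, 0 °C; then 2, 0 °C to rt
Reagents that add atoms: none
Why: Williamson ether synthesis in which the alkoxide displaces iodide from the unhindered iodomethyl carbon; no stereocentre is involved.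

**Step 2**
Reactants: 4 tributyl{[(4-methoxybenzyl)oxy]methyl}stannane; 5 3-ethoxycyclopent-2-en-1-one
Product: 8 3-{[(4-methoxybenzyl)oxy]methyl}cyclopent-2-en-1-one, via alkoxymethyllithium 6 (not isolated), via lithium carbinolate 7 (not isolated)
Conditions: n-BuLi, THF, -78 °C; then 5, -78 to 0 °C; then 1 M aq HCl, rt
Reagents that add atoms: water, O
Why: Tin-lithium exchange gives the alkoxymethyllithium, which adds 1,2 to the vinylogous ester, and acid then releases the transposed enone (Stork-Danheiser transposition).

**Step 3**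
Reactants: 8 3-{[(4-methoxybenzyl)oxy]methyl}cyclopent-2-en-1-one
Product: 10 (7S)-trimethylsilyl enol ether {[(3S)-3-{[(4-methoxybenzyl)oxy]methyl}-3-methylcyclopent-1-en-1-yl]oxy}trimethylsilane, via dimethylaluminium enolate 9 (not isolated)
Conditions: AlMe3 (2 equiv), Cu(O2CC4H3S) (copper thiophene-2-carboxylate, 5 mol %), (S,S)-N,N-bis[1-(naphthalen-2-yl)ethyl]dibenzo[d,f][1,3,2]dioxaphosphepin-6-amine (10 mol %), Et2O, -30 °C; then Me3SiOTf, -30 to 0 °C
Reagents that add atoms: trimethylaluminium, C[Al](C)C; trimethylsilyl trifluoromethanesulfonate, C[Si](C)(C)OS(=O)(=O)C(F)(F)F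
Why: Copper-catalysed asymmetric conjugate addition of AlMe3 to a β-substituted cyclopentenone, in which the chiral phosphoramidite-copper complex picks the enone face and sets the quaternary C7 as S, while O-silylation of the aluminium enolate stores the C6=C10 enolate regiochemistry.

**Step 4**
Reactants: 11 3-methylbut-3-en-1-ol
Product: 12 3-methylbut-3-enal
Conditions: Dess-Martin periodinane, CH2Cl2, 0 °C to rt; used at once as a dried solution
Reagents that add atoms: none
Why: Dess-Martin oxidation runs without base, so the β,γ-alkene should not drift into conjugation.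

**Step 5**
Reactants: 10 (7S)-trimethylsilyl enol ether; 12 3-methylbut-3-enal
Product: 15 anti aldol (2S,3S)-2-[(1S)-1-hydroxy-3-methylbut-3-enyl]-3-{[(4-methoxybenzyl)oxy]methyl}-3-methylcyclopentan-1-one (5S,6S,7S), via lithium enolate 13 (not isolated), via dibutylboron enolate 14 (not isolated)
Conditions: MeLi, THF, 0 °C; Bu2BOTf, -78 °C; 12, -78 to -20 °C; H2O2, MeOH, pH 7 buffer, 0 °C
Reagents that add atoms: none
Why: Cleavage of the silyl enol ether and lithium-to-boron exchange give the regiodefined, non-basic E(O)-boron enolate, whose Zimmerman-Traxler chair should give the anti aldol (C5 S next to C6 S), the aldehyde arriving on the enolate face opposite the larger CH2OPMB group on C7 so that the new C6 arm is trans to C1.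

**Step 6**
Reactants: 15 anti aldol
Product: 16 C5 triethylsilyl ether of 15 (5S,6S,7S)
Conditions: Et3SiOTf, 2,6-lutidine, CH2Cl2, -78 °C
Reagents that add atoms: triethylsilyl trifluoromethanesulfonate, CC[Si](CC)(CC)OS(=O)(=O)C(F)(F)F
Why: Low-temperature silylation caps the C5 hydroxyl without touching C6, so that no aldolate able to undergo retro-aldol cleavage can form in step 7.

**Step 7**
Reactants: 16 C5 triethylsilyl ether
Product: 18 diol (1R,2S,3S)-2-[(1S)-1-hydroxy-3-methylbut-3-enyl]-1-isopropyl-3-{[(4-methoxybenzyl)oxy]methyl}-3-methylcyclopentan-1-ol (5S,6S,7S,10R), via C5 silyl ether carbinol 17 (not isolated)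
Conditions: CeCl3 (anhydrous), iPrMgCl, THF, -78 °C; then 16, -78 to 0 °C; then 1 M aq HCl, THF, rt
Reagents that add atoms: isopropylmagnesium chloride, CC(C)[Mg]Cl
Why: Organocerium 1,2-addition, whose low basicity holds back enolisation and β-hydride reduction, should attack the C10 carbonyl from the face opposite the adjacent C6 side chain (isopropyl trans and hydroxyl cis to that chain, 10R), and the dilute acid then removes the triethylsilyl group.

**Step 8**
Reactants: 18 diol; 19 3,4-dimethoxybenzoyl chloride (veratroyl chloride)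
Product: 20 C5 veratrate with free C10 hydroxyl and C1 PMB ether (5S,6S,7S,10R)
Conditions: Et3N, DMAP (cat.), CH2Cl2, 0 °C to rt
Reagents that add atoms: none
Why: DMAP-catalysed acylation takes the secondary C5 hydroxyl, because the tertiary C10 hydroxyl between isopropyl and C6 is too hindered to compete.

**Step 9**
Reactants: 20 C5 veratrate PMB ether
Product: 21 C1 primary alcohol (5S,6S,7S,10R)
Conditions: DDQ, CH2Cl2-pH 7 buffer, 0 °C to rt
Reagents that add atoms: none
Why: Oxidative PMB cleavage by hydride abstraction from the electron-rich benzylic CH2, which the veratrate (no benzylic C-H, ring deactivated by its carbonyl) and the alkene should survive.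

**Step 10**
Reactants: 21 C1 primary alcohol
Product: 22 C1 aldehyde (5S,6S,7S,10R)
Conditions: Dess-Martin periodinane, CH2Cl2, rt
Reagents that add atoms: none
Why: Dess-Martin oxidation of the neopentyl primary alcohol leaves the tertiary alcohol alone, and the aldehyde has no α-hydrogen on C7 to epimerise.

**Step 11**
Reactants: 22 C1 aldehyde
Product: 23 C1 vinyl carbinols as a mixture of C1 epimers (5S,6S,7S,10R)
Conditions: CH2=CHMgBr (2.5 equiv), THF, -78 °C; aq NH4Cl
Reagents that add atoms: vinylmagnesium bromide, C=C[Mg]Br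
Why: Grignard 1,2-addition after deprotonation of the C10 hydroxyl, the aldehyde being far more electrophilic than the hindered aryl ester at this temperature; a Felkin-Anh reading (C6 large, C8 medium, CH3 small) predicts mainly the 1S epimer, so this C1 configuration is not relied on and is erased in step 12.

**Step 12**
Reactants: 23 C1 vinyl carbinols
Product: 24 C1 vinyl ketone (5S,6S,7S,10R)
Conditions: Dess-Martin periodinane, CH2Cl2, 0 °C to rt
Reagents that add atoms: none
Why: Dess-Martin oxidation converges both allylic epimers on one enone under neutral conditions that spare ester, alkenes and tertiary alcohol.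

**Step 13**
Reactants: 24 C1 vinyl ketone
Product: 25 (1R)-vinyl carbinol (1R,5S,6S,7S,10R)
Conditions: (S)-2-methyl-CBS-oxazaborolidine (0.5 equiv), catecholborane, toluene, -78 to -40 °C; MeOH, then aq NaHCO3
Reagents that add atoms: none
Why: Corey-Bakshi-Shibata reduction, in which the (S)-oxazaborolidine should bind the ketone with the tertiary-alkyl C7 side as large group and the vinyl as small group and deliver hydride to give the 1R carbinol, the same sense as Felkin-Anh attack anti to C6, while catecholborane leaves both alkenes and the ester alone.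

**Step 14**
Reactants: 25 (1R)-vinyl carbinol
Product: 26 ring B diene with C1 tert-butyldimethylsilyl ether, C5 veratrate, C3 isopropenyl group and free C10 hydroxyl (1R,5S,6S,7S,10R)
Conditions: tBuMe2SiOTf (1.2 equiv), 2,6-lutidine, CH2Cl2, -78 to 0 °C
Reagents that add atoms: tert-butyldimethylsilyl trifluoromethanesulfonate, CC(C)(C)[Si](C)(C)OS(=O)(=O)C(F)(F)F
Why: The silyl triflate reaches the hindered secondary allylic hydroxyl, whereas the buried tertiary C10 hydroxyl should stay free at low temperature with only a slight excess of reagent.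

**Step 15**
Reactants: 26 ring B diene
Product: 27 bicyclic C1 tert-butyldimethylsilyl ether with C5 veratrate and free C10 hydroxyl (1R,5S,6S,7S,10R)
Conditions: (H2IMes)(PCy3)Cl2Ru=CHPh (second-generation Grubbs catalyst, 10 mol %), 1,4-benzoquinone (20 mol %), toluene (0.002 M), 80 °C, argon sparge
Reagents that add atoms: none
Why: After phosphine loss the ruthenium alkylidene exchanges with the monosubstituted C1 vinyl group to sit on C2, adds intramolecularly across the C3 isopropenyl alkene to a ruthenacyclobutane, and cycloreversion releases C2=C3 and Ru=CH2, ethene leaving with the argon stream. The closest known reaction type is ring-closing metathesis of a vinyl group and a 1,1-disubstituted alkene to a trisubstituted cycloheptene with N-heterocyclic carbene ruthenium catalysts. Ring A closes as a seven-membered carbocycle by this intramolecular [2+2] cycloaddition-cycloreversion, trans-fused to ring B, and the ring size allows only the Z alkene. No stereocentre is made or touched, since C1, C5, C6, C7 and C10 are sp3 spectators set in steps 3, 5, 7 and 13. Cyclisation has to outrun intermolecular metathesis and ruthenium hydride-induced alkene migration, which is secured by high dilution, by the trans arms on C6 and C7 standing gauche so that C2 and C3 are within reach, by the silyl cap on the C1 oxygen and by benzoquinone as hydride scavenger. The angelate is kept out until later because an α,β-unsaturated ester on the C1 oxygen could close a butenolide with the same vinyl group.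

**Step 16**
Reactants: 27 bicyclic silyl ether
Product: 28 bicyclic C1 allylic alcohol with C5 veratrate (1R,5S,6S,7S,10R)
Conditions: Bu4NF, AcOH (1:1), THF, 0 °C to rt
Reagents that add atoms: none
Why: Fluoride-induced desilylation, buffered with acetic acid so that no free alkoxide is present to move the veratroyl group from the C5 oxygen to the C1 or C10 oxygen.

**Step 17**
Reactants: 28 bicyclic C1 allylic alcohol; 29 angelic acid, (Z)-2-methylbut-2-enoic acid
Product: 31 target CNP0142353.1 (1R,5S,6S,7S,10R), via mixed anhydride 30 (not isolated)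
Conditions: 2,4,6-trichlorobenzoyl chloride, Et3N, toluene, rt; then 28, toluene, 80 °C
Reagents that add atoms: none
Why: Yamaguchi esterification run without a nucleophilic pyridine catalyst, so the alcohol attacks the less hindered angeloyl carbonyl of the mixed anhydride with no conjugate addition-elimination path to the E (tiglate) isomer, and the tertiary C10 hydroxyl stays unacylated.

**Compound list**
1 | 4-methoxybenzyl alcohol | OCc1ccc(OC)cc1 | starting material
2 | tributyl(iodomethyl)stannane | CCCC[Sn](CCCC)(CCCC)CI | starting material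
3 | sodium 4-methoxybenzyl alkoxide | [Na+].[O-]Cc1ccc(OC)cc1 | intermediate
4 | tributyl{[(4-methoxybenzyl)oxy]methyl}stannane | CCCC[Sn](CCCC)(CCCC)COCc1ccc(OC)cc1 | intermediate
5 | 3-ethoxycyclopent-2-en-1-one | CCOC1=CC(=O)CC1 | starting material
6 | [(4-methoxybenzyl)oxy]methyllithium | [Li]COCc1ccc(OC)cc1 | intermediate
7 | lithium 3-ethoxy-1-{[(4-methoxybenzyl)oxy]methyl}cyclopent-2-en-1-olate (racemic) | CCOC1=CC(O[Li])(COCc2ccc(OC)cc2)CC1 | intermediate
8 | 3-{[(4-methoxybenzyl)oxy]methyl}cyclopent-2-en-1-one | O=C1C=C(COCc2ccc(OC)cc2)CC1 | intermediate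
9 | (7S)-dimethylaluminium enolate | C[Al](C)OC1=C[C@](C)(CC1)COCc1ccc(OC)cc1 | intermediate
10 | (7S)-trimethylsilyl enol ether | C[Si](C)(C)OC1=C[C@](C)(CC1)COCc1ccc(OC)cc1 | intermediate
11 | 3-methylbut-3-en-1-ol | C=C(C)CCO | starting material
12 | 3-methylbut-3-enal | C=C(C)CC=O | intermediate
13 | (7S)-lithium enolate | [Li]OC1=C[C@](C)(CC1)COCc1ccc(OC)cc1 | intermediate
14 | (7S)-dibutylboron enolate | CCCCB(CCCC)OC1=C[C@](C)(CC1)COCc1ccc(OC)cc1 | intermediate
15 | anti aldol (5S,6S,7S) | C=C(C)C[C@H](O)[C@@H]2[C@](C)(CCC2=O)COCc1ccc(OC)cc1 | intermediate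
16 | C5 triethylsilyl ether of the aldol | C=C(C)C[C@H](O[Si](CC)(CC)CC)[C@@H]2[C@](C)(CCC2=O)COCc1ccc(OC)cc1 | intermediate
17 | C10 isopropyl carbinol, C5 triethylsilyl ether (5S,6S,7S,10R) | C=C(C)C[C@H](O[Si](CC)(CC)CC)[C@@H]2[C@](C)(CC[C@@]2(O)C(C)C)COCc1ccc(OC)cc1 | intermediate
18 | C5,C10-diol, C1 PMB ether | C=C(C)C[C@H](O)[C@@H]2[C@](C)(CC[C@@]2(O)C(C)C)COCc1ccc(OC)cc1 | intermediate
19 | 3,4-dimethoxybenzoyl chloride | COc1ccc(C(=O)Cl)cc1OC | starting material
20 | C5 veratrate, C1 PMB ether | C=C(C)C[C@H](OC(=O)c1ccc(OC)c(OC)c1)[C@@H]2[C@](C)(CC[C@@]2(O)C(C)C)COCc1ccc(OC)cc1 | intermediate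
21 | C5 veratrate, C1 primary alcohol | C=C(C)C[C@H](OC(=O)c1ccc(OC)c(OC)c1)[C@@H]2[C@](C)(CC[C@@]2(O)C(C)C)CO | intermediate
22 | C5 veratrate, C1 aldehyde | C=C(C)C[C@H](OC(=O)c1ccc(OC)c(OC)c1)[C@@H]2[C@](C)(CC[C@@]2(O)C(C)C)C=O | intermediate
23 | C1 vinyl carbinols (C1 epimers) | C=C(C)C[C@H](OC(=O)c1ccc(OC)c(OC)c1)[C@@H]2[C@](C)(CC[C@@]2(O)C(C)C)C(O)C=C | intermediate
24 | C1 vinyl ketone | C=C(C)C[C@H](OC(=O)c1ccc(OC)c(OC)c1)[C@@H]2[C@](C)(CC[C@@]2(O)C(C)C)C(=O)C=C | intermediate
25 | (1R)-vinyl carbinol | C=C(C)C[C@H](OC(=O)c1ccc(OC)c(OC)c1)[C@@H]2[C@](C)(CC[C@@]2(O)C(C)C)[C@H](O)C=C | intermediate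
26 | ring B diene, C1 tert-butyldimethylsilyl ether (metathesis precursor) | C=C(C)C[C@H](OC(=O)c1ccc(OC)c(OC)c1)[C@@H]2[C@](C)(CC[C@@]2(O)C(C)C)[C@H](O[Si](C)(C)C(C)(C)C)C=C | intermediate
27 | bicyclic C1 silyl ether, C5 veratrate (metathesis product) | CC(C)(C)[Si](C)(C)O[C@@H]1C=C(C)C[C@H](OC(=O)c2ccc(OC)c(OC)c2)[C@@H]2[C@]1(C)CC[C@@]2(O)C(C)C | intermediate
28 | bicyclic C1 allylic alcohol, C5 veratrate | O[C@@H]1C=C(C)C[C@H](OC(=O)c2ccc(OC)c(OC)c2)[C@@H]2[C@]1(C)CC[C@@]2(O)C(C)C | intermediate
29 | angelic acid | C/C=C(/C)C(=O)O | starting material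
30 | angelic 2,4,6-trichlorobenzoic anhydride | C/C=C(/C)C(=O)OC(=O)c1c(Cl)cc(Cl)cc1Cl | intermediate
31 | CNP0142353.1 (1R,5S,6S,7S,10R) | C/C=C(/C)C(=O)O[C@@H]1C=C(C)C[C@H](OC(=O)c2ccc(OC)c(OC)c2)[C@@H]2[C@]1(C)CC[C@@]2(O)C(C)C | target

**Total step count:** 17. **Longest linear sequence:** 16 (steps 1-3 and 5-17).

**Steps most likely to fail**

**Step 15.**
- Risk: ruthenium may load slowly on the C1 vinyl group, which is flanked by the silyl ether and the quaternary C7. Catalyst decay, intermolecular coupling or alkene migration could then outrun ring closure.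
- Fallback: a relay ring-closing metathesis across the same C2=C3 bond, setting out from aldehyde 22 and coming back at 27.
- Hex-5-enal is turned by Takai olefination (CHI3, CrCl2, THF, 0 °C) into (E)-1-iodohepta-1,6-diene F1.
- Nozaki-Hiyama-Kishi coupling of F1 with 22 (CrCl2, NiCl2 cat., DMF, rt) should give the C1 heptadienyl carbinols F2 as C1 epimers.
- Dess-Martin oxidation then gives the dienone F3. CBS reduction as in step 13 gives the (1R)-heptadienyl carbinol F4, and tBuMe2SiOTf with 2,6-lutidine gives the relay silyl ether F5.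
- With the same catalyst, ruthenium enters at the unhindered terminal alkene of the relay arm, expels cyclopentene and is thereby delivered onto C2. Closure on the isopropenyl group then gives 27.

**Step 5.**
- Risk: three processes could erode the step. The acidic β,γ-unsaturated aldehyde may transfer a proton and drift into conjugation. The anti preference in the chair may be weak next to the quaternary C7. The enolate may discriminate poorly between its CH3 face and its CH2OPMB face.
- Fallback: the C5-C6 and C4-C5 bonds are made separately, setting out from silyl enol ether 10 and coming back at diol 18.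
- Mukaiyama hydroxymethylation of 10 (aq formaldehyde, Sc(OTf)3 cat., THF) gives the C6 hydroxymethyl ketone F6. Only the face question is left here, on a small ketol whose epimers can be separated.
- Et3SiOTf with 2,6-lutidine gives its silyl ether F7. Isopropylcerium addition as in step 7 gives the silylated C10 carbinol F8, and dilute HCl gives the primary-tertiary diol F9.
- TEMPO with PhI(OAc)2 oxidises only the primary alcohol, to the C5 aldehyde F10.
- Methallylboration with (-)-B-methallyldiisopinocampheylborane (from (+)-α-pinene; Et2O, -78 °C, oxidative work-up) should add to the Si face under reagent control. This sets 5S and gives 18.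

**Step 17.**
- Risk: acylation of the neopentyl allylic C1 hydroxyl may be slow. Z-to-E isomerisation of the activated angelate, or ionisation of the allylic alcohol on long heating, could then compete.
- Fallback: the angelate alkene is built on the oxygen, setting out from 28 and coming back at 31.
- Steglich esterification of 28 with 2-[bis(2,2,2-trifluoroethoxy)phosphoryl]propanoic acid (EDC, DMAP, CH2Cl2) gives the C1 phosphonopropionate F11. DMAP is allowed here because there is no alkene geometry to lose.
- Still-Gennari olefination (KN(SiMe3)2, 18-crown-6, THF, -78 °C, then acetaldehyde) should form the Z-trisubstituted alkene and give 31.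

**Further compounds**
F1 | step 15 | (E)-1-iodohepta-1,6-diene | C=CCCC/C=C/I
F2 | step 15 | C1 heptadienyl carbinols (C1 epimers) | C=C(C)C[C@H](OC(=O)c1ccc(OC)c(OC)c1)[C@@H]2[C@](C)(CC[C@@]2(O)C(C)C)C(O)/C=C/CCCC=C
F3 | step 15 | C1 dienone | C=C(C)C[C@H](OC(=O)c1ccc(OC)c(OC)c1)[C@@H]2[C@](C)(CC[C@@]2(O)C(C)C)C(=O)/C=C/CCCC=C
F4 | step 15 | (1R)-heptadienyl carbinol | C=C(C)C[C@H](OC(=O)c1ccc(OC)c(OC)c1)[C@@H]2[C@](C)(CC[C@@]2(O)C(C)C)[C@H](O)/C=C/CCCC=C
F5 | step 15 | relay silyl ether | C=C(C)C[C@H](OC(=O)c1ccc(OC)c(OC)c1)[C@@H]2[C@](C)(CC[C@@]2(O)C(C)C)[C@H](O[Si](C)(C)C(C)(C)C)/C=C/CCCC=C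
F6 | step 5 | (2S,3S)-2-(hydroxymethyl)-3-{[(4-methoxybenzyl)oxy]methyl}-3-methylcyclopentan-1-one | OC[C@@H]2[C@](C)(CCC2=O)COCc1ccc(OC)cc1
F7 | step 5 | triethylsilyl ether of F6 | CC[Si](CC)(CC)OC[C@@H]2[C@](C)(CCC2=O)COCc1ccc(OC)cc1
F8 | step 5 | silylated C10 isopropyl carbinol | CC[Si](CC)(CC)OC[C@@H]2[C@](C)(CC[C@@]2(O)C(C)C)COCc1ccc(OC)cc1
F9 | step 5 | primary-tertiary diol | OC[C@@H]2[C@](C)(CC[C@@]2(O)C(C)C)COCc1ccc(OC)cc1
F10 | step 5 | C5 aldehyde | O=C[C@@H]2[C@](C)(CC[C@@]2(O)C(C)C)COCc1ccc(OC)cc1
F11 | step 17 | C1 2-[bis(2,2,2-trifluoroethoxy)phosphoryl]propanoate of 28 | CC(C(=O)O[C@@H]1C=C(C)C[C@H](OC(=O)c2ccc(OC)c(OC)c2)[C@@H]2[C@]1(C)CC[C@@]2(O)C(C)C)P(=O)(OCC(F)(F)F)OCC(F)(F)F
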